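**Strategy**

The carbocycle made of C4a, C5, C6, C7, C8 and C8a is closed in the final ring-forming step at C7–C8. Its C8 ketone beside the tertiary carbinol C7 is an α-ketol, so a C8 aldehyde is made nucleophilic by polarity reversal and added to the C7 carbonyl of a methyl 1,2-diketone. This single carbene-catalysed crossed benzoin step forms the ring, the C7–C8 bond and the quaternary C7 stereocentre under catalyst control. Its precursor is a monocyclic 4H-pyran-4-ylidene, built from a maltol-type pyranone, that carries a formyl group at the later C8a and an open, O-silylated 2,3-dioxobutylidene chain at the later C4a. Butyrylation and desilylation complete the synthesis.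

Key step: step 6

Remark: atoms are numbered as in the isochromene skeleton of the target (C1, O2, C3, C4, C4a, C5 to C8, C8a); the exocyclic double bond of the pyran-4-ylidenes 6 to 10 is a push–pull bond that should isomerise freely and is drawn without geometry; the triazolium salt, commercial in both mirror-image forms, is used as the one that delivers the 7S ketol.

**Route**

Step 1
Reactants: 1 3-methoxy-2-methyl-4H-pyran-4-one; 2 tert-butyl(2-iodoethoxy)diphenylsilane
Product: 3 2-[3-(tert-butyldiphenylsilyloxy)propyl]-3-methoxy-4H-pyran-4-one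
Conditions: LiN(SiMe3)2, THF, −78 °C; then 2, N,N'-dimethylpropyleneurea, −78 to 0 °C
Reagents that add atoms: none
Why: γ-Deprotonation of the 2-methyl group should give the cross-conjugated dienolate of the pyranone, which is alkylated at the exocyclic carbon by the primary iodide (vinylogous enolate alkylation).

Step 2
Reactants: 3 2-[3-(tert-butyldiphenylsilyloxy)propyl]-3-methoxy-4H-pyran-4-one; 4 2-(tert-butyldiphenylsilyloxy)-N-methoxy-N-methylacetamide
Product: 6 2-(tert-butyldiphenylsilyloxy)-2-{2-[3-(tert-butyldiphenylsilyloxy)propyl]-3-methoxy-4H-pyran-4-ylidene}-N-methoxy-N-methylacetamide, via tertiary carbinol adduct 5 (not isolated)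
Conditions: 4, LiN(iPr)2, THF, −78 °C; CeCl3, −78 °C; then 3, −78 °C; AcOH; then pyridinium p-toluenesulfonate (cat.), CH2Cl2, 0 °C to rt
Reagents that add atoms: none
Why: The weakly basic, oxophilic cerium amide enolate should add to the pyranone carbonyl carbon (aldol addition), and mild acid should then ionise the tertiary carbinol to a pyrylium ion that loses the acidic C5 proton to give the conjugated pyran-4-ylidene (Knoevenagel-type condensation).

Step 3
Reactants: 6 2-(tert-butyldiphenylsilyloxy)-2-{2-[3-(tert-butyldiphenylsilyloxy)propyl]-3-methoxy-4H-pyran-4-ylidene}-N-methoxy-N-methylacetamide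
Product: 7 2-(tert-butyldiphenylsilyloxy)-2-{2-[3-(tert-butyldiphenylsilyloxy)propyl]-5-iodo-3-methoxy-4H-pyran-4-ylidene}-N-methoxy-N-methylacetamide
Conditions: N-iodosuccinimide, NaHCO3, MeCN, −20 to 0 °C, dark
Reagents that add atoms: N-iodosuccinimide O=C1CCC(=O)N1I
Why: Electrophilic iodination of the dienol ether should take place at the only free nucleophilic carbon, C5 of the pyran (the later C8a, β to the ring oxygen), as in the 3-halogenation of 4-pyranones (electrophilic substitution).

Step 4
Reactants: 7 2-(tert-butyldiphenylsilyloxy)-2-{2-[3-(tert-butyldiphenylsilyloxy)propyl]-5-iodo-3-methoxy-4H-pyran-4-ylidene}-N-methoxy-N-methylacetamide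
Product: 9 1-(tert-butyldiphenylsilyloxy)-1-{2-[3-(tert-butyldiphenylsilyloxy)propyl]-5-iodo-3-methoxy-4H-pyran-4-ylidene}butane-2,3-dione, via 1-ethoxyvinyl ketone 8 (not isolated)
Conditions: ethyl vinyl ether, tert-butyllithium, THF, −78 to 0 °C; then 7, −78 °C; aq. NH4Cl; then 1 M HCl, THF, 0 °C to rt
Reagents that add atoms: ethyl vinyl ether C=COCC (used as 1-ethoxyvinyllithium [Li]C(=C)OCC); water O
Why: The N-methoxy-N-methylamide should stop at the ketone stage through its chelated tetrahedral intermediate, acyl substitution at −78 °C being faster than iodine–lithium exchange between two alkenyl partners, and acid hydrolysis of the enol ether should then reveal the methyl 1,2-diketone (acylation of an acetyl anion equivalent).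

Step 5
Reactants: 9 1-(tert-butyldiphenylsilyloxy)-1-{2-[3-(tert-butyldiphenylsilyloxy)propyl]-5-iodo-3-methoxy-4H-pyran-4-ylidene}butane-2,3-dione
Product: 10 4-[1-(tert-butyldiphenylsilyloxy)-2,3-dioxobutylidene]-6-[3-(tert-butyldiphenylsilyloxy)propyl]-5-methoxy-4H-pyran-3-carbaldehyde
Conditions: Pd(PPh3)4 (5 mol %), CO (3 atm), Bu3SnH (slow addition), THF, 50 °C
Reagents that add atoms: carbon monoxide [C-]#[O+]
Why: Oxidative addition of the alkenyl iodide to zerovalent palladium, CO insertion and hydride transfer from the stannane should give the aldehyde under neutral conditions (palladium-catalysed reductive carbonylation of an alkenyl iodide).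

Step 6
Reactants: 10 4-[1-(tert-butyldiphenylsilyloxy)-2,3-dioxobutylidene]-6-[3-(tert-butyldiphenylsilyloxy)propyl]-5-methoxy-4H-pyran-3-carbaldehyde
Product: 11 (7S)-5-(tert-butyldiphenylsilyloxy)-3-[3-(tert-butyldiphenylsilyloxy)propyl]-7-hydroxy-4-methoxy-7-methyl-6H-isochromene-6,8(7H)-dione
Conditions: cis-2-(pentafluorophenyl)-5a,10b-dihydro-4H,6H-indeno[2,1-b][1,2,4]triazolo[4,3-d][1,4]oxazin-2-ium tetrafluoroborate (10 mol %; the enantiomer that gives the 7S ketol), Et3N (10 mol %), toluene, rt
Reagents that add atoms: none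
Why: The triazolylidene released from the salt should add to the C8 aldehyde, and proton transfer gives the hydroxy-enamine (acyl anion equivalent) whose C8 attacks the C7 carbonyl of the methyl 1,2-diketone before the carbene is lost from the α-ketol. The closest known reaction type is the enantioselective carbene-catalysed intramolecular crossed aldehyde–ketone benzoin reaction, which turns 2-(3-oxoalkyl)aryl aldehydes into six-membered tertiary α-ketols. The carbocycle (C4a, C5, C6, C7, C8, C8a) is closed by a 6-exo-trig attack on the C7 carbonyl, and the thermally mobile push–pull C4a=C5 bond supplies the isomer in which the diketone chain faces the formyl group. The new C7 stereocentre is set by the chiral aminoindanol-derived carbene, which shields one face of the hydroxy-enamine so that the C7 carbonyl is attacked on the face that leads to 7S. The step needs attack at C7 and not at C6 (five-membered ring), and acyl anion rather than homoenolate or C1-addition chemistry: C6 is a deactivated vinylogous ester carbonyl next to the silyloxy group whereas C7 is an activated methyl ketone, and the electron-poor N-pentafluorophenyl carbene with a weak amine base favours the benzoin pathway.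

Step 7
Reactants: 11 (7S)-5-(tert-butyldiphenylsilyloxy)-3-[3-(tert-butyldiphenylsilyloxy)propyl]-7-hydroxy-4-methoxy-7-methyl-6H-isochromene-6,8(7H)-dione
Product: 12 (7S)-5-(tert-butyldiphenylsilyloxy)-3-[3-(tert-butyldiphenylsilyloxy)propyl]-4-methoxy-7-methyl-6,8-dioxo-7,8-dihydro-6H-isochromen-7-yl butanoate
Conditions: butyric anhydride, 4-(dimethylamino)pyridine (cat.), pyridine, CH2Cl2, rt to 40 °C
Reagents that add atoms: butyric anhydride CCCC(=O)OC(=O)CCC
Why: Nucleophile-catalysed acylation should esterify the tertiary α-ketol, the only free hydroxyl, without touching the bonds at C7, so the configuration is retained (esterification).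

Step 8
Reactants: 12 (7S)-5-(tert-butyldiphenylsilyloxy)-3-[3-(tert-butyldiphenylsilyloxy)propyl]-4-methoxy-7-methyl-6,8-dioxo-7,8-dihydro-6H-isochromen-7-yl butanoate
Product: 13 (7S)-5-hydroxy-3-(3-hydroxypropyl)-4-methoxy-7-methyl-6,8-dioxo-7,8-dihydro-6H-isochromen-7-yl butanoate
Conditions: HF·pyridine, pyridine, THF, 0 °C to rt
Reagents that add atoms: none
Why: Fluoride should cleave the silyl enol ether at C5 and the primary silyl ether under mildly acidic conditions that leave the tertiary butanoate and the C7 stereocentre untouched (desilylation).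

**Compound list**

1 | 3-methoxy-2-methyl-4H-pyran-4-one | CC1=C(OC)C(=O)C=CO1 | starting material
2 | tert-butyl(2-iodoethoxy)diphenylsilane | CC(C)(C)[Si](OCCI)(c1ccccc1)c1ccccc1 | starting material
3 | 2-[3-(tert-butyldiphenylsilyloxy)propyl]-3-methoxy-4H-pyran-4-one | COC1=C(CCCO[Si](c2ccccc2)(c2ccccc2)C(C)(C)C)OC=CC1=O | intermediate
4 | 2-(tert-butyldiphenylsilyloxy)-N-methoxy-N-methylacetamide | CON(C)C(=O)CO[Si](c1ccccc1)(c1ccccc1)C(C)(C)C | starting material
5 | 2-(tert-butyldiphenylsilyloxy)-2-{2-[3-(tert-butyldiphenylsilyloxy)propyl]-4-hydroxy-3-methoxy-4H-pyran-4-yl}-N-methoxy-N-methylacetamide (diastereomer mixture, not isolated) | CON(C)C(=O)C(O[Si](c1ccccc1)(c1ccccc1)C(C)(C)C)C1(O)C=COC(CCCO[Si](c2ccccc2)(c2ccccc2)C(C)(C)C)=C1OC | intermediate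
6 | 2-(tert-butyldiphenylsilyloxy)-2-{2-[3-(tert-butyldiphenylsilyloxy)propyl]-3-methoxy-4H-pyran-4-ylidene}-N-methoxy-N-methylacetamide | CON(C)C(=O)C(O[Si](c1ccccc1)(c1ccccc1)C(C)(C)C)=C1C=COC(CCCO[Si](c2ccccc2)(c2ccccc2)C(C)(C)C)=C1OC | intermediate
7 | 2-(tert-butyldiphenylsilyloxy)-2-{2-[3-(tert-butyldiphenylsilyloxy)propyl]-5-iodo-3-methoxy-4H-pyran-4-ylidene}-N-methoxy-N-methylacetamide | CON(C)C(=O)C(O[Si](c1ccccc1)(c1ccccc1)C(C)(C)C)=C1C(I)=COC(CCCO[Si](c2ccccc2)(c2ccccc2)C(C)(C)C)=C1OC | intermediate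
8 | 1-(tert-butyldiphenylsilyloxy)-1-{2-[3-(tert-butyldiphenylsilyloxy)propyl]-5-iodo-3-methoxy-4H-pyran-4-ylidene}-3-ethoxybut-3-en-2-one (not isolated) | C=C(OCC)C(=O)C(O[Si](c1ccccc1)(c1ccccc1)C(C)(C)C)=C1C(I)=COC(CCCO[Si](c2ccccc2)(c2ccccc2)C(C)(C)C)=C1OC | intermediate
9 | 1-(tert-butyldiphenylsilyloxy)-1-{2-[3-(tert-butyldiphenylsilyloxy)propyl]-5-iodo-3-methoxy-4H-pyran-4-ylidene}butane-2,3-dione | CC(=O)C(=O)C(O[Si](c1ccccc1)(c1ccccc1)C(C)(C)C)=C1C(I)=COC(CCCO[Si](c2ccccc2)(c2ccccc2)C(C)(C)C)=C1OC | intermediate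
10 | 4-[1-(tert-butyldiphenylsilyloxy)-2,3-dioxobutylidene]-6-[3-(tert-butyldiphenylsilyloxy)propyl]-5-methoxy-4H-pyran-3-carbaldehyde | CC(=O)C(=O)C(O[Si](c1ccccc1)(c1ccccc1)C(C)(C)C)=C1C(C=O)=COC(CCCO[Si](c2ccccc2)(c2ccccc2)C(C)(C)C)=C1OC | intermediate
11 | (7S)-5-(tert-butyldiphenylsilyloxy)-3-[3-(tert-butyldiphenylsilyloxy)propyl]-7-hydroxy-4-methoxy-7-methyl-6H-isochromene-6,8(7H)-dione | O[C@@]1(C)C(=O)C2=COC(CCCO[Si](c3ccccc3)(c3ccccc3)C(C)(C)C)=C(OC)C2=C(O[Si](c3ccccc3)(c3ccccc3)C(C)(C)C)C1=O | intermediate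
12 | (7S)-5-(tert-butyldiphenylsilyloxy)-3-[3-(tert-butyldiphenylsilyloxy)propyl]-4-methoxy-7-methyl-6,8-dioxo-7,8-dihydro-6H-isochromen-7-yl butanoate | CCCC(=O)O[C@@]1(C)C(=O)C2=COC(CCCO[Si](c3ccccc3)(c3ccccc3)C(C)(C)C)=C(OC)C2=C(O[Si](c3ccccc3)(c3ccccc3)C(C)(C)C)C1=O | intermediate
13 | (7S)-5-hydroxy-3-(3-hydroxypropyl)-4-methoxy-7-methyl-6,8-dioxo-7,8-dihydro-6H-isochromen-7-yl butanoate (CNP0439446.2) | CCCC(=O)O[C@@]1(C)C(=O)C2=COC(CCCO)=C(OC)C2=C(O)C1=O | target

**Step count and risks**

Total step count: 8. Longest linear sequence: 8 steps (1 to 13).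

Steps most likely to fail:

Step 6 (key step). The carbene may add reversibly to the electrophilic C1 of the pyranylidene or to the diketone, the acyl anion equivalent may form slowly from the donor-conjugated aldehyde, or the attack may occur with poor facial selectivity, so that the ring does not close or closes with low enantiomeric purity. The fallback closes the same ring by an anionic (Parham-type) cyclisation, with C7 set beforehand by self-regeneration of the lactic acid stereocentre; it sets out from 7 and comes back at 12. Reduction of the N-methoxy-N-methylamide of 7 with iBu2AlH (THF, −78 °C) should give pyranylidene aldehyde F1. The lithium enolate (LiN(iPr)2, THF, −78 °C) of commercial (2S,5S)-2-tert-butyl-5-methyl-1,3-dioxolan-4-one (C[C@@H]1O[C@H](C(C)(C)C)OC1=O) should add to F1 on the face anti to the tert-butyl group to give aldol adduct F2, which holds the quaternary carbon of the later C7. Dess–Martin periodinane should oxidise the carbinol to ketone F3. Iodine–lithium exchange (tert-butyllithium, THF, −100 °C) and attack of the C8a carbanion on the dioxolanone carbonyl should close the carbocycle; the hemiketal loses pivalaldehyde, and the tertiary lithium alkoxide is acylated in the same flask with butyric anhydride to give 12.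

Step 2. Proton transfer from the acidic γ-CH2 of 3 to the enolate, addition at C6 of the pyranone in place of the carbonyl carbon, or oxygen-to-oxygen silyl migration in the adduct may prevent the condensation. The fallback activates the electrophile in place of the nucleophile; it sets out from 3 and comes back at 6. Methyl triflate (CH2Cl2, rt) should O-methylate 3 to 4-methoxypyrylium triflate F4. Ketene silyl acetal F5, made from methyl 2-(tert-butyldiphenylsilyloxy)acetate with LiN(iPr)2 and Me3SiCl, should add at C4 of F4 with loss of methanol (addition–elimination at the γ-position of a 4-alkoxypyrylium salt, 2,6-lutidine, CH2Cl2, −40 °C to rt) to give pyranylidene methyl ester F6. Aminolysis with Me(MeO)NMgCl (from N,O-dimethylhydroxylamine hydrochloride and iPrMgCl, THF, −20 °C) should convert F6 into 6.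

Step 5. The tin hydride may reduce the 1,2-diketone or the carbon–iodine bond faster than CO insertion takes place. The fallback brings in C8 by electrophilic formylation before the diketone exists; it sets out from 6 and comes back at 10. Vilsmeier–Haack formylation of 6 (POCl3, DMF, 0 °C; aq. NaOAc) at the free C5 position of the pyran should give aldehyde F7. The aldehyde is masked as dimethyl acetal F8 (HC(OMe)3, pyridinium p-toluenesulfonate, MeOH). 1-Ethoxyvinyllithium (THF, −78 °C) should then add to the N-methoxy-N-methylamide to give enol ether ketone F9, and 1 M HCl in THF should hydrolyse the enol ether and the acetal together to give 10.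

Further compounds
F1 | step 6 | 2-(tert-butyldiphenylsilyloxy)-2-{2-[3-(tert-butyldiphenylsilyloxy)propyl]-5-iodo-3-methoxy-4H-pyran-4-ylidene}acetaldehyde | O=CC(O[Si](c1ccccc1)(c1ccccc1)C(C)(C)C)=C1C(I)=COC(CCCO[Si](c2ccccc2)(c2ccccc2)C(C)(C)C)=C1OC
F2 | step 6 | (2S,5R)-2-tert-butyl-5-(2-(tert-butyldiphenylsilyloxy)-2-{2-[3-(tert-butyldiphenylsilyloxy)propyl]-5-iodo-3-methoxy-4H-pyran-4-ylidene}-1-hydroxyethyl)-5-methyl-1,3-dioxolan-4-one (carbinol epimers) | C[C@]1(C(O)C(O[Si](c2ccccc2)(c2ccccc2)C(C)(C)C)=C2C(I)=COC(CCCO[Si](c3ccccc3)(c3ccccc3)C(C)(C)C)=C2OC)O[C@H](C(C)(C)C)OC1=O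
F3 | step 6 | (2S,5R)-2-tert-butyl-5-((tert-butyldiphenylsilyloxy){2-[3-(tert-butyldiphenylsilyloxy)propyl]-5-iodo-3-methoxy-4H-pyran-4-ylidene}acetyl)-5-methyl-1,3-dioxolan-4-one | C[C@]1(C(=O)C(O[Si](c2ccccc2)(c2ccccc2)C(C)(C)C)=C2C(I)=COC(CCCO[Si](c3ccccc3)(c3ccccc3)C(C)(C)C)=C2OC)O[C@H](C(C)(C)C)OC1=O
F4 | step 2 | 2-[3-(tert-butyldiphenylsilyloxy)propyl]-3,4-dimethoxypyrylium trifluoromethanesulfonate | COc1c(CCCO[Si](c2ccccc2)(c2ccccc2)C(C)(C)C)[o+]ccc1OC.[O-]S(=O)(=O)C(F)(F)F
F5 | step 2 | 2-(tert-butyldiphenylsilyloxy)-1-methoxy-1-(trimethylsilyloxy)ethene | COC(O[Si](C)(C)C)=CO[Si](c1ccccc1)(c1ccccc1)C(C)(C)C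
F6 | step 2 | methyl 2-(tert-butyldiphenylsilyloxy)-2-{2-[3-(tert-butyldiphenylsilyloxy)propyl]-3-methoxy-4H-pyran-4-ylidene}acetate | COC(=O)C(O[Si](c1ccccc1)(c1ccccc1)C(C)(C)C)=C1C=COC(CCCO[Si](c2ccccc2)(c2ccccc2)C(C)(C)C)=C1OC
F7 | step 5 | 2-(tert-butyldiphenylsilyloxy)-2-{2-[3-(tert-butyldiphenylsilyloxy)propyl]-5-formyl-3-methoxy-4H-pyran-4-ylidene}-N-methoxy-N-methylacetamide | CON(C)C(=O)C(O[Si](c1ccccc1)(c1ccccc1)C(C)(C)C)=C1C(C=O)=COC(CCCO[Si](c2ccccc2)(c2ccccc2)C(C)(C)C)=C1OC
F8 | step 5 | 2-(tert-butyldiphenylsilyloxy)-2-{2-[3-(tert-butyldiphenylsilyloxy)propyl]-5-(dimethoxymethyl)-3-methoxy-4H-pyran-4-ylidene}-N-methoxy-N-methylacetamide | CON(C)C(=O)C(O[Si](c1ccccc1)(c1ccccc1)C(C)(C)C)=C1C(C(OC)OC)=COC(CCCO[Si](c2ccccc2)(c2ccccc2)C(C)(C)C)=C1OC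
F9 | step 5 | 1-(tert-butyldiphenylsilyloxy)-1-{2-[3-(tert-butyldiphenylsilyloxy)propyl]-5-(dimethoxymethyl)-3-methoxy-4H-pyran-4-ylidene}-3-ethoxybut-3-en-2-one | C=C(OCC)C(=O)C(O[Si](c1ccccc1)(c1ccccc1)C(C)(C)C)=C1C(C(OC)OC)=COC(CCCO[Si](c2ccccc2)(c2ccccc2)C(C)(C)C)=C1OC
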